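**Plan**

Labels: ring A is the oxolane O1–C2(Ar)–C3–C4–C5; C9 is the hydroxymethyl carbon on C3 and C7' the aroyl carbon on C4 (Ar = 3,4-dimethoxyphenyl, Ar' = 3,4,5-trimethoxyphenyl).
Enabling feature: in ring A the C9 hydroxymethyl on C3 and the oxygen-bearing C7' on C4 are cis, so C9 can be passed from a silyl ether on the C7' oxygen to C3 of a C2=C3 enol ether through a six-membered siloxane ring B.
Cuts, in retrosynthetic order: C7'=O to C7'–OH; C9–OH to C9–Si; C3–C9 and C2–H (radical closure of ring B); O1–C2 (alkynol cycloisomerisation to ring A); C4–C7' (allenylzinc plus aldehyde); C3–C4 (acetylide plus aldehyde).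
Forward: the chain is joined in steps 1–5, ring A closes in step 8, ring B closes in step 11, then ring B is opened oxidatively and C7' is oxidised.
Stereochemistry: C4 comes from a propargylic carbinol set by Noyori transfer hydrogenation and transferred by anti-SN2'/syn-SE2' substitution; C7' (anti, erased at the end) from the cyclic addition transition state; C3 from the tether anchored at C4; C2 from hydrogen-atom transfer to the convex face.

Key step: step 11

Remark: (tert-butyldimethylsilyloxy)acetaldehyde 2 is taken as a commercial reagent; it is otherwise made from methyl glycolate (TBSCl, then DIBAL-H).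

**Route**

Step 1
Reactants: 1 4-ethynyl-1,2-dimethoxybenzene; 2 (tert-butyldimethylsilyloxy)acetaldehyde
Product: 4 rac-1-[(tert-butyldimethylsilyl)oxy]-4-(3,4-dimethoxyphenyl)but-3-yn-2-ol, via lithium (3,4-dimethoxyphenyl)acetylide 3 (not isolated)
Conditions: n-BuLi, THF, −78 °C; then 2, −78 to 0 °C; H2O
Reagents that add atoms: none
Why: Deprotonation of the terminal alkyne and 1,2-addition of the lithium acetylide to the aldehyde forms the C3–C4 bond; the carbinol is racemic here and is set in step 3.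

Step 2
Reactants: 4 rac-1-[(tert-butyldimethylsilyl)oxy]-4-(3,4-dimethoxyphenyl)but-3-yn-2-ol
Product: 5 1-[(tert-butyldimethylsilyl)oxy]-4-(3,4-dimethoxyphenyl)but-3-yn-2-one
Conditions: MnO2 (activated, excess), CH2Cl2, rt
Reagents that add atoms: none
Why: Activated MnO2 oxidises propargylic alcohols to ynones under neutral conditions that should leave the silyl ether and the aryl ethers intact.

Step 3
Reactants: 5 1-[(tert-butyldimethylsilyl)oxy]-4-(3,4-dimethoxyphenyl)but-3-yn-2-one
Product: 6 (2S)-1-[(tert-butyldimethylsilyl)oxy]-4-(3,4-dimethoxyphenyl)but-3-yn-2-ol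
Conditions: Ru[(R,R)-TsDPEN](p-cymene) (1 mol %), i-PrOH, rt
Reagents that add atoms: none
Why: Noyori asymmetric transfer hydrogenation of an ynone, in which the alkyne plays the role of the aryl group of an aryl ketone, so the (R,R)-ligand should give the (S)-carbinol (the descriptor is S because CH2OSi outranks the alkynyl carbon).

Step 4
Reactants: 6 (2S)-1-[(tert-butyldimethylsilyl)oxy]-4-(3,4-dimethoxyphenyl)but-3-yn-2-ol
Product: 7 (2S)-1-[(tert-butyldimethylsilyl)oxy]-4-(3,4-dimethoxyphenyl)but-3-yn-2-yl methanesulfonate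
Conditions: MsCl, Et3N, CH2Cl2, −78 to −20 °C; used crude
Reagents that add atoms: methanesulfonyl chloride, CS(=O)(=O)Cl
Why: Sulfonylation of the secondary alcohol occurs at oxygen with retention at carbon and gives the leaving group needed for the propargylation.

Step 5
Reactants: 7 (2S)-1-[(tert-butyldimethylsilyl)oxy]-4-(3,4-dimethoxyphenyl)but-3-yn-2-yl methanesulfonate; 8 3,4,5-trimethoxybenzaldehyde
Product: 10 (1S,2R)-2-{[(tert-butyldimethylsilyl)oxy]methyl}-4-(3,4-dimethoxyphenyl)-1-(3,4,5-trimethoxyphenyl)but-3-yn-1-ol, via allenyl(ethyl)zinc 9 (not isolated)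
Conditions: Pd(OAc)2 (5 mol %), PPh3 (5 mol %), Et2Zn (3 equiv), THF, −78 to −20 °C; aq NH4Cl
Reagents that add atoms: none
Why: Marshall–Tamaru propargylation, in which zerovalent palladium displaces the mesylate anti (SN2'), transmetalation to zinc with retention gives the (aS)-allenylzinc 9, and cyclic SE2' addition to the aldehyde forms C4–C7' on the face opposite the departed mesylate (C4 = R), the chair-like transition state setting the anti carbinol (C7' = S).

Step 6
Reactants: 10 (1S,2R)-2-{[(tert-butyldimethylsilyl)oxy]methyl}-4-(3,4-dimethoxyphenyl)-1-(3,4,5-trimethoxyphenyl)but-3-yn-1-ol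
Product: 11 tert-butyl{[(2R)-4-(3,4-dimethoxyphenyl)-2-[(S)-(3,4,5-trimethoxyphenyl)(triisopropylsilyloxy)methyl]but-3-yn-1-yl]oxy}dimethylsilane
Conditions: TIPSOTf, 2,6-lutidine, CH2Cl2, 0 °C to rt
Reagents that add atoms: triisopropylsilyl trifluoromethanesulfonate, CC(C)[Si](OS(=O)(=O)C(F)(F)F)(C(C)C)C(C)C
Why: Silyl triflate silylation caps the hindered benzylic C7' hydroxyl with a group that should outlast removal of the primary TBS ether and later fall to fluoride without acid.

Step 7
Reactants: 11 tert-butyl{[(2R)-4-(3,4-dimethoxyphenyl)-2-[(S)-(3,4,5-trimethoxyphenyl)(triisopropylsilyloxy)methyl]but-3-yn-1-yl]oxy}dimethylsilane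
Product: 12 (2R)-4-(3,4-dimethoxyphenyl)-2-[(S)-(3,4,5-trimethoxyphenyl)(triisopropylsilyloxy)methyl]but-3-yn-1-ol
Conditions: HF·pyridine, pyridine, THF, 0 °C
Reagents that add atoms: none
Why: Buffered HF·pyridine cleaves a primary TBS ether much faster than a secondary TIPS ether, so only the C5 hydroxyl should be freed.

Step 8
Reactants: 12 (2R)-4-(3,4-dimethoxyphenyl)-2-[(S)-(3,4,5-trimethoxyphenyl)(triisopropylsilyloxy)methyl]but-3-yn-1-ol
Product: 13 {(S)-[(3R)-5-(3,4-dimethoxyphenyl)-2,3-dihydrofuran-3-yl](3,4,5-trimethoxyphenyl)methoxy}triisopropylsilane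
Conditions: Ph3PAuNTf2 (2 mol %), CH2Cl2, 4 Å MS, rt; Et3N quench
Reagents that add atoms: none
Why: Gold-catalysed 5-endo-dig hydroalkoxylation of a homopropargylic alcohol, in which the primary hydroxyl attacks the gold-activated alkyne at the aryl-bearing carbon C2 and protodeauration closes ring A as the enol ether without touching C4.

Step 9
Reactants: 13 {(S)-[(3R)-5-(3,4-dimethoxyphenyl)-2,3-dihydrofuran-3-yl](3,4,5-trimethoxyphenyl)methoxy}triisopropylsilane
Product: 14 (S)-[(3R)-5-(3,4-dimethoxyphenyl)-2,3-dihydrofuran-3-yl](3,4,5-trimethoxyphenyl)methanol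
Conditions: Bu4NF, THF, 0 °C to rt
Reagents that add atoms: none
Why: Fluoride cleaves the silyl ether under basic conditions that the acid-sensitive aryl enol ether should tolerate.

Step 10
Reactants: 14 (S)-[(3R)-5-(3,4-dimethoxyphenyl)-2,3-dihydrofuran-3-yl](3,4,5-trimethoxyphenyl)methanol; 15 (bromomethyl)chlorodimethylsilane
Product: 16 (bromomethyl){(S)-[(3R)-5-(3,4-dimethoxyphenyl)-2,3-dihydrofuran-3-yl](3,4,5-trimethoxyphenyl)methoxy}dimethylsilane
Conditions: Et3N, DMAP (cat.), CH2Cl2, 0 °C; filtered and used crude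
Reagents that add atoms: none
Why: Amine-mediated O-silylation of the secondary alcohol with the chlorosilane installs the radical precursor on the C7' oxygen; the hydrolytically labile silyl ether is carried on without chromatography.

Step 11
Reactants: 16 (bromomethyl){(S)-[(3R)-5-(3,4-dimethoxyphenyl)-2,3-dihydrofuran-3-yl](3,4,5-trimethoxyphenyl)methoxy}dimethylsilane
Product: 17 (2R,3S,4R,7'S)-cis-fused oxolane–siloxane bicycle (ring B = C9H2–SiMe2–O–C7'H(Ar') bridging C3 and C4 of ring A; Ar on C2 cis to C9)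
Conditions: Bu3SnH (1.3 equiv, syringe pump), AIBN (cat.), benzene (0.01 M), 80 °C
Reagents that add atoms: none
Why: The tributyltin radical abstracts bromine to give a nucleophilic silylmethyl radical, which adds 6-exo-trig to C3 of the aryl enol ether, closing the six-membered siloxane ring B (C9–Si–O–C7'–C4–C3) and leaving a benzylic, oxygen-stabilised radical at C2 that is reduced by Bu3SnH. The closest known reaction type is the radical cyclisation of (bromomethyl)dimethylsilyl ethers of allylic and homoallylic alcohols, including closures onto cyclic enol ethers. Because the tether is anchored on the oxygen of the C4 side chain, C9 can only reach the face of C3 on which that side chain sits, so C3 is set cis to C7' (cis ring fusion) by C4 alone. The C2 radical should then take hydrogen on the convex face, opposite the newly fused ring B, which places the aryl group cis to C9 and completes the all-cis array. The step needs 6-exo over 7-endo closure and cyclisation over direct reduction or 1,5-hydrogen transfer from C4–H; the aryl and oxygen substituents at C2 hinder endo attack and stabilise the exo radical, and slow addition of the stannane at high dilution keeps chain transfer slow. In the chair-like transition state the trimethoxyphenyl group on C7' can sit equatorial, so the relay centre should not oppose closure.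

Step 12
Reactants: 17 (2R,3S,4R,7'S)-cis-fused oxolane–siloxane bicycle
Product: 18 (S)-[(3R,4R,5R)-5-(3,4-dimethoxyphenyl)-4-(hydroxymethyl)oxolan-3-yl](3,4,5-trimethoxyphenyl)methanol
Conditions: 30 % H2O2, KF, KHCO3, THF–MeOH, rt
Reagents that add atoms: hydrogen peroxide, OO
Why: Tamao oxidation, in which fluoride-activated hydroperoxide attacks silicon, the C9–Si bond migrates to oxygen with retention and the Si–O bond to C7' is hydrolysed, giving the C9/C7' diol.

Step 13
Reactants: 18 (S)-[(3R,4R,5R)-5-(3,4-dimethoxyphenyl)-4-(hydroxymethyl)oxolan-3-yl](3,4,5-trimethoxyphenyl)methanol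
Product: 19 [(3R,4R,5R)-5-(3,4-dimethoxyphenyl)-4-(hydroxymethyl)oxolan-3-yl](3,4,5-trimethoxyphenyl)methanone
Conditions: MnO2 (activated), CH2Cl2, rt
Reagents that add atoms: none
Why: Activated MnO2 oxidises the benzylic secondary alcohol selectively over the saturated primary alcohol under neutral conditions, which should leave the epimerisable C4 centre next to the new ketone unchanged.

**Compound list**

1 | 4-ethynyl-1,2-dimethoxybenzene | COc1ccc(C#C)cc1OC | starting material
2 | (tert-butyldimethylsilyloxy)acetaldehyde | CC(C)(C)[Si](C)(C)OCC=O | starting material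
3 | lithium (3,4-dimethoxyphenyl)acetylide (formed in the flask) | COc1ccc(C#C[Li])cc1OC | intermediate
4 | rac-1-[(tert-butyldimethylsilyl)oxy]-4-(3,4-dimethoxyphenyl)but-3-yn-2-ol | COc1ccc(C#CC(O)CO[Si](C)(C)C(C)(C)C)cc1OC | intermediate
5 | 1-[(tert-butyldimethylsilyl)oxy]-4-(3,4-dimethoxyphenyl)but-3-yn-2-one | COc1ccc(C#CC(=O)CO[Si](C)(C)C(C)(C)C)cc1OC | intermediate
6 | (2S)-1-[(tert-butyldimethylsilyl)oxy]-4-(3,4-dimethoxyphenyl)but-3-yn-2-ol | COc1ccc(C#C[C@H](O)CO[Si](C)(C)C(C)(C)C)cc1OC | intermediate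
7 | (2S)-1-[(tert-butyldimethylsilyl)oxy]-4-(3,4-dimethoxyphenyl)but-3-yn-2-yl methanesulfonate | COc1ccc(C#C[C@H](OS(C)(=O)=O)CO[Si](C)(C)C(C)(C)C)cc1OC | intermediate
8 | 3,4,5-trimethoxybenzaldehyde | COc1cc(C=O)cc(OC)c1OC | starting material
9 | (aS)-[4-[(tert-butyldimethylsilyl)oxy]-1-(3,4-dimethoxyphenyl)buta-1,2-dien-1-yl](ethyl)zinc (formed in the flask) | CC[Zn]C(c1ccc(OC)c(OC)c1)=[C@@]=C([H])CO[Si](C)(C)C(C)(C)C | intermediate
10 | (1S,2R)-2-{[(tert-butyldimethylsilyl)oxy]methyl}-4-(3,4-dimethoxyphenyl)-1-(3,4,5-trimethoxyphenyl)but-3-yn-1-ol | COc1ccc(C#C[C@H](CO[Si](C)(C)C(C)(C)C)[C@H](O)c2cc(OC)c(OC)c(OC)c2)cc1OC | intermediate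
11 | tert-butyl{[(2R)-4-(3,4-dimethoxyphenyl)-2-[(S)-(3,4,5-trimethoxyphenyl)(triisopropylsilyloxy)methyl]but-3-yn-1-yl]oxy}dimethylsilane | COc1ccc(C#C[C@H](CO[Si](C)(C)C(C)(C)C)[C@H](O[Si](C(C)C)(C(C)C)C(C)C)c2cc(OC)c(OC)c(OC)c2)cc1OC | intermediate
12 | (2R)-4-(3,4-dimethoxyphenyl)-2-[(S)-(3,4,5-trimethoxyphenyl)(triisopropylsilyloxy)methyl]but-3-yn-1-ol | COc1ccc(C#C[C@H](CO)[C@H](O[Si](C(C)C)(C(C)C)C(C)C)c2cc(OC)c(OC)c(OC)c2)cc1OC | intermediate
13 | {(S)-[(3R)-5-(3,4-dimethoxyphenyl)-2,3-dihydrofuran-3-yl](3,4,5-trimethoxyphenyl)methoxy}triisopropylsilane | COc1ccc(cc1OC)C2=C[C@H](CO2)[C@H](O[Si](C(C)C)(C(C)C)C(C)C)c3cc(OC)c(OC)c(OC)c3 | intermediate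
14 | (S)-[(3R)-5-(3,4-dimethoxyphenyl)-2,3-dihydrofuran-3-yl](3,4,5-trimethoxyphenyl)methanol | COc1ccc(cc1OC)C2=C[C@H](CO2)[C@H](O)c3cc(OC)c(OC)c(OC)c3 | intermediate
15 | (bromomethyl)chlorodimethylsilane | C[Si](C)(Cl)CBr | starting material
16 | (bromomethyl){(S)-[(3R)-5-(3,4-dimethoxyphenyl)-2,3-dihydrofuran-3-yl](3,4,5-trimethoxyphenyl)methoxy}dimethylsilane | COc1ccc(cc1OC)C2=C[C@H](CO2)[C@H](O[Si](C)(C)CBr)c3cc(OC)c(OC)c(OC)c3 | intermediate
17 | (2R,3S,4R,7'S)-cis-fused oxolane–siloxane bicycle: ring B (C9H2–SiMe2–O–C7'H(Ar')) fused across C3–C4 of ring A, Ar on C2 cis to C9 | COc1ccc(cc1OC)[C@@H]2OC[C@H]3[C@@H]2C[Si](C)(C)O[C@@H]3c4cc(OC)c(OC)c(OC)c4 | intermediate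
18 | (S)-[(3R,4R,5R)-5-(3,4-dimethoxyphenyl)-4-(hydroxymethyl)oxolan-3-yl](3,4,5-trimethoxyphenyl)methanol | COc1ccc([C@@H]2OC[C@H]([C@H](O)c3cc(OC)c(OC)c(OC)c3)[C@@H]2CO)cc1OC | intermediate
19 | [(3R,4R,5R)-5-(3,4-dimethoxyphenyl)-4-(hydroxymethyl)oxolan-3-yl](3,4,5-trimethoxyphenyl)methanone | COc1ccc([C@@H]2OC[C@H](C(=O)c3cc(OC)c(OC)c(OC)c3)[C@@H]2CO)cc1OC | target

**Step count and risks**

Total step count: 13. Longest linear sequence: 13 steps (1 to 19); compounds 2, 8 and 15 each enter in a single step.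

Steps most likely to fail:

1. Step 11. The silylmethyl radical may be reduced before it cyclises, it may abstract the doubly activated C4–H through a six-membered transition state, or hydrogen delivery at C2 may lose its facial preference. The fallback brings C9 in as an electrophile and sets C2 and C3 by hydrogenation. It sets out from enol ether 13. Vilsmeier–Haack formylation (POCl3, DMF, 0 °C; aq NaOAc) at the nucleophilic C3 should give the 3-formyl-2-aryl-4,5-dihydrofuran F1. Luche reduction (NaBH4, CeCl3·7H2O, MeOH, −40 °C) should give the allylic alcohol F2. Hydrogenation of the tetrasubstituted enol ether (H2, Rh/Al2O3, EtOAc) from the face opposite the bulky C4 side chain should add both hydrogens trans to C7' and give the all-cis silyl ether F3. Cleavage of the silyl ether with Bu4NF brings the sequence back to the route at diol 18.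

2. Step 5. Chirality transfer may erode through racemisation of the allenylmetal species, silanolate may be lost by 1,4-elimination to an enyne, or the aldehyde may add at the zinc-bearing carbon.

3. Step 8. The acid-sensitive aryl enol ether may be hydrated or take up a second alcohol under the gold catalyst, or the alkyne may fail to turn over. The fallback replaces metal activation by electrophilic cyclisation and sets out from alkynol 12. 5-Endo-dig iodoetherification (I2, NaHCO3, MeCN, 0 °C) should give the 4-iodo-2,3-dihydrofuran F4. Palladium-catalysed formate reduction of the vinyl iodide (Pd(OAc)2, PPh3, HCO2H, Et3N, DMF, 60 °C) should then rejoin the route at 13.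

Further compounds
F1 | step 11 | (4R)-2-(3,4-dimethoxyphenyl)-4-[(S)-(3,4,5-trimethoxyphenyl)(triisopropylsilyloxy)methyl]-4,5-dihydrofuran-3-carbaldehyde | COc1ccc(cc1OC)C2=C(C=O)[C@H](CO2)[C@H](O[Si](C(C)C)(C(C)C)C(C)C)c3cc(OC)c(OC)c(OC)c3
F2 | step 11 | [(4R)-2-(3,4-dimethoxyphenyl)-4-[(S)-(3,4,5-trimethoxyphenyl)(triisopropylsilyloxy)methyl]-4,5-dihydrofuran-3-yl]methanol | COc1ccc(cc1OC)C2=C(CO)[C@H](CO2)[C@H](O[Si](C(C)C)(C(C)C)C(C)C)c3cc(OC)c(OC)c(OC)c3
F3 | step 11 | [(2R,3R,4R)-2-(3,4-dimethoxyphenyl)-4-[(S)-(3,4,5-trimethoxyphenyl)(triisopropylsilyloxy)methyl]oxolan-3-yl]methanol | COc1ccc([C@@H]2OC[C@H]([C@H](O[Si](C(C)C)(C(C)C)C(C)C)c3cc(OC)c(OC)c(OC)c3)[C@@H]2CO)cc1OC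
F4 | step 8 | {(S)-[(3R)-5-(3,4-dimethoxyphenyl)-4-iodo-2,3-dihydrofuran-3-yl](3,4,5-trimethoxyphenyl)methoxy}triisopropylsilane | COc1ccc(cc1OC)C2=C(I)[C@H](CO2)[C@H](O[Si](C(C)C)(C(C)C)C(C)C)c3cc(OC)c(OC)c(OC)c3
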